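Start from the constants: none is given, so read one off the runs and turn it into a time at the charged amounts.

all flasks: enzyme 0.042 mol%

| charge | substrate | remark | time |
|---|---|---|---|
| Tuesday's | 10 mM | run made earlier |  |
| Saturday's | 14 mM | run made earlier |  |
| Friday's | 22 mM | run made earlier |  |
| cedar | 10 mM | a closed flask charged with all of it at once and left for 2.5 d | 2.5 d |
| elm | 10 mM | a single well-mixed tank run continuously and read at steady state, 2.5 d in it on average |  |
| alder | 10 mM (fed, over 2.00 d) | a stirred flask in which substrate is dosed at a steady rate over 2.00 d without added volume, worked up at 2.5 d | 2.5 d |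
| larch | 10 mM | a single well-mixed tank run continuously and read at steady state, 7.50 d in it on average |  |

| run | time / d | target / % | substrate / % |
|---|---|---|---|
| Tuesday's | 0.208 | 10.0 | 88.2 |
| Tuesday's | 0.500 | 20.5 | 76.0 |
| Tuesday's | 1.04 | 28.4 | 60.7 |
| Tuesday's | 2.50 | 32.6 | 37.2 |
| Saturday's | 0.250 | 21.3 | 74.9 |
| Saturday's | 0.500 | 32.0 | 59.1 |
| Saturday's | 1.25 | 39.6 | 35.7 |
| Saturday's | 3.00 | 37.3 | 18.1 |
| Friday's | 0.250 | 36.2 | 58.1 |
| Friday's | 0.500 | 47.5 | 37.9 |
| Friday's | 1.25 | 49.7 | 18.0 |
| Friday's | 3.00 | 43.8 | 5.9 |

(scatter of a reading: 0.5 percentage points)

* the set-up with the highest amount of target at the outlet or at the end, in percent of the substrate put in ("none" if the first two lie within 2 percentage points) (cedar / elm / alder / larch / none)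
* amount of target at the outlet or at the end, in percent of the substrate put in, cedar
* amount of target at the outlet or at the end, in percent of the substrate put in, elm
* amount of target at the outlet or at the end, in percent of the substrate put in, alder
* amount of target at the outlet or at the end, in percent of the substrate put in, larch

- the stated concentrations are those of everything mixed, before any reaction; amounts are the same in each set-up
- the feed brings no volume worth counting
- the earlier runs were made in a closed, stirred flask

Look first at something odd in Tuesday's run. Between 1.04 d and 2.50 d the substrate falls by 24 percentage points, yet the target rises by 4.2 points. Subtract both from the charge: this gap, the mass-balance deficit, grows from 10.9 % to 30.2 %, so the substrate is going somewhere besides the target.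

Now test whether the gap grows with substrate share times target share. Over the last two readings of each run, divide the mean of that product by the growth rate of the gap, then multiply by the run's charge over Tuesday's.

| Run | Charge | Scaled time |
|---|---|---|
| Tuesday's | 10 mM | 1.11 d |
| Saturday's | 14 mM | 1.29 d |
| Friday's | 22 mM | 1.23 d |

Take their mean, 1.21 d, as the gap time at 10 mM: the product of the two shares over the growth rate of the gap.

Use it on a tank at steady state, where the outlet gap equals residence time times the product of shares over the gap time. Guess larch's substrate at Tuesday's last share; the balance then gives 19.0 % target. Cedar repeats Tuesday's recipe and time, so expect 32.6 %, which is more than that guessed larch figure.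

The forecast names cedar, with 32.6 % for cedar on the ground “Cedar is simply Tuesday's 2.5 d point”, and with 22 % for elm, 27.5 % for alder and 17 % for larch, the last of these lower than my larch figure.

The flask gives cedar first: cedar 32.1 %, elm 20.6 %, alder 27.3 %, larch 17.0 %.

    substrate + target → side product (k = 0.0290 M⁻¹ min⁻¹)
    substrate + enzyme → target + enzyme, rate k2*[substrate]^3*[enzyme]/(1 + ([substrate]/Kh2)^3) (15.0 mM, k = 22000 M⁻³ s⁻¹)

The gap is the side product, counted as two. Put larch's substrate 40.3 % and target 17.0 % into the tank rule: it gives 42.3 %, and larch holds 42.8 % side product. Now ask whether cedar has come to rest. At 2.50 d cedar holds 38.3 % substrate and 32.1 % target, and the gap time puts the growth of its gap at 0.102 d⁻¹ as a share of the charge, so cedar has not come to rest. At ten times the time, 25.0 d, cedar's target is down by 18 points to 14.2 %, and with 4.01 % substrate left the gap time still puts the growth of the gap at 0.00471 d⁻¹.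

The readings are simulated on assumed constants, and the scatter is random.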